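**Retrosynthetic overview**
1. Torilin ⇐ Mitsunobu angeloylation with inversion at C8, then Sc(OTf)₃-catalysed acetylation of the tertiary C11–OH ⇐ 8-epi-8,11-dihydroxyguai-4-en-3-one (**14**).
2. The cyclopentenone is closed last, by intramolecular aldol condensation of a cycloheptane-1,4-diketone (**13**). The seven-membered ring is formed first, by RCM.
3. Key bond C7–C11: the nucleophilic radical Me₂C•–OH (photo-HAT from 2-propanol) adds in Giese fashion to C7 of 4-hydroxycycloheptenone **11**. This sets the tertiary carbinol and the C7 centre anti to C8–OH.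
4. The cycloheptenone comes from RCM of a diene made from (S)-β-methyl-δ-valerolactone (C5–C1–C10(C14)–C9–C8 chain, C10 stereocentre). The lactone is alkylated trans with 1-bromobut-2-yne, which supplies C2–C4 and C15; the alkyne becomes the C3 ketone by carbonyl-directed hydration.

Assumption: the ester in the SMILES is the (Z)-2-methylbut-2-enoate (angelate), and enantiopure (S)-β-methyl-δ-valerolactone is commercially available.

---

**Step 1**
Reactants: **1** (S)-4-methyltetrahydro-2H-pyran-2-one; **2** 1-bromobut-2-yne
Product: **3** (3R,4S)-3-(but-2-yn-1-yl)-4-methyltetrahydropyran-2-one (3,4-trans)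
Conditions: LDA, THF, −78 °C; then **2**, −78 → 0 °C
Reagents that add atoms: 1-bromobut-2-yne, CC#CCBr (butynyl group)
Why: Lactone enolate alkylation takes place anti to the 4-methyl group, giving the trans-3,4-disubstituted lactone. This sets C1 trans to the C10 methyl, as in the target (C1 is α to the carbonyl and is also thermodynamically trans).

**Step 2**
Reactants: **3**; **4** N,O-dimethylhydroxylamine
Product: **5** (2R,3S)-2-(but-2-yn-1-yl)-5-hydroxy-N-methoxy-N,3-dimethylpentanamide
Conditions: AlMe₃, MeNH(OMe)·HCl, CH₂Cl₂, 0 °C → rt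
Reagents that add atoms: N,O-dimethylhydroxylamine, CNOC
Why: Weinreb-type aminolysis opens the lactone to a hydroxy Weinreb amide. The alkyne and both stereocentres are untouched.

**Step 3**
Reactants: **5**
Product: **6** (2R,3S)-2-(but-2-yn-1-yl)-N-methoxy-N,3-dimethyl-5-oxopentanamide
Conditions: Dess–Martin periodinane, NaHCO₃, CH₂Cl₂, rt
Reagents that add atoms: none
Why: Mild oxidation of the primary alcohol to the aldehyde (C8) leaves the Weinreb amide and alkyne intact and does not epimerise the β-stereocentre C10.

**Step 4**
Reactants: **6**; **7** vinylmagnesium bromide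
Product: **8** (4R,5S,7S)-4-(but-2-yn-1-yl)-7-hydroxy-5-methylnona-1,8-dien-3-one, formed together with its 7R epimer (~1:1)
Conditions: **7** (3.5 equiv), THF, −78 → 0 °C; NH₄Cl work-up
Reagents that add atoms: vinylmagnesium bromide, C=C[Mg]Br (two vinyl groups)
Why: Grignard addition to the aldehyde gives the C8 allylic alcohol as an epimer mixture. The Weinreb chelate survives until quench and then collapses to the vinyl ketone. The 7S epimer drawn (OH trans to the 5-methyl) is the one carried on, after separation at step 5.

**Step 5**
Reactants: **8**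
Product: **9** (4S,6S,7R)-7-(but-2-yn-1-yl)-4-hydroxy-6-methylcyclohept-2-en-1-one (ring alkene Z; 4-OH and 7-butynyl cis to each other, both trans to the 6-methyl)
Conditions: Hoveyda–Grubbs II (5 mol%), CH₂Cl₂ (3 mM), 40 °C; chromatographic separation of the C8 epimers
Reagents that add atoms: none (ethylene is lost)
Why: Ring-closing metathesis of the vinyl ketone with the allylic alcohol forms the seven-membered Z-enone, which carries the C6=C7 acceptor for the radical step. Diastereomer separation fixes the C8 configuration.

**Step 6**
Reactants: **9**; **10** water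
Product: **11** (4S,6S,7R)-4-hydroxy-6-methyl-7-(2-oxobutyl)cyclohept-2-en-1-one
Conditions: Ph₃PAuCl/AgSbF₆ (5 mol%), MeOH–H₂O (10:1), 60 °C
Reagents that add atoms: water, O
Why: Gold-catalysed alkyne hydration is directed by the C5 carbonyl oxygen, which attacks C3 (5-exo). This gives the C3 ketone regioselectively and so the 1,4-diketone needed for the later aldol.

**Step 7**
Reactants: **11**; **12** 2-propanol
Product: **13** (3S,4S,6S,7R)-4-hydroxy-3-(2-hydroxypropan-2-yl)-6-methyl-7-(2-oxobutyl)cycloheptan-1-one
Conditions: (n-Bu₄N)₄W₁₀O₃₂ (2 mol%), iPrOH (30 equiv), MeCN, 390 nm, 25 °C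
Reagents that add atoms: 2-propanol, CC(C)O (Me₂C(OH)– and H)
Why: Proposed new method: decatungstate photo-HAT on 2-propanol gives the nucleophilic Me₂C•OH radical, which adds Giese-fashion to C7, the β-carbon of the enone. The resulting α-keto radical is reduced by back-HAT and protonated at C6. The closest known reaction is the decatungstate-photocatalysed Giese addition of alcohols to cyclic enones. Attack anti to the pseudo-axial C8–OH (and to the C1 side chain) places C11 on the face opposite O8, i.e. cis to the 10-methyl, and forms the C7–C11 bond.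

**Step 8**
Reactants: **13**
Product: **14** 8-epi-8,11-dihydroxyguai-4-en-3-one (8-OH trans to 10-Me; C11 and 10-Me cis)
Conditions: KOH, MeOH–H₂O (9:1), 40 °C
Reagents that add atoms: none (H₂O is lost)
Why: Intramolecular aldol condensation: the C4 enolate of the ethyl ketone attacks the C5 ketone (5-exo), and dehydration gives the conjugated 4-methylcyclopent-2-enone. The bridged alternative (C6 enolate onto C3) is strained. The existing stereocentres are not touched, and C1 is expected to stay trans to C10–Me under mild base.

**Step 9**
Reactants: **14**; **15** angelic acid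
Product: **16** 8-O-angeloyl-11-hydroxyguai-4-en-3-one (C8 inverted to the natural configuration)
Conditions: PPh₃, DIAD, **15** (3 equiv), THF, 0 °C → rt
Reagents that add atoms: angelic acid, C/C=C(/C)C(=O)O
Why: Mitsunobu esterification proceeds by SN2 at the secondary C8 carbinol and inverts it, so O8 becomes cis to C11 and to the 10-methyl. The tertiary alcohol and the enone do not react, and the Z-alkene of the acid is retained.

**Step 10**
Reactants: **16**; **17** acetic anhydride
Product: **18** torilin
Conditions: Ac₂O, Sc(OTf)₃ (5 mol%), MeCN, 0 °C → rt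
Reagents that add atoms: acetic anhydride, CC(=O)OC(C)=O (acetyl group)
Why: Lewis-acid-catalysed acylation of the hindered tertiary alcohol gives the C11 acetate. The enone and the angelate survive these mild conditions.

---

**Compound list**
1 | (S)-4-methyltetrahydro-2H-pyran-2-one | O=C1OCC[C@H](C)C1 | starting material
2 | 1-bromobut-2-yne | CC#CCBr | starting material
3 | (3R,4S)-3-(but-2-yn-1-yl)-4-methyltetrahydropyran-2-one | O=C1OCC[C@H](C)[C@H]1CC#CC | intermediate
4 | N,O-dimethylhydroxylamine | CNOC | starting material
5 | (2R,3S)-2-(but-2-yn-1-yl)-5-hydroxy-N-methoxy-N,3-dimethylpentanamide | OCC[C@H](C)[C@@H](CC#CC)C(=O)N(C)OC | intermediate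
6 | (2R,3S)-2-(but-2-yn-1-yl)-N-methoxy-N,3-dimethyl-5-oxopentanamide | O=CC[C@H](C)[C@@H](CC#CC)C(=O)N(C)OC | intermediate
7 | vinylmagnesium bromide | C=C[Mg]Br | starting material
8 | (4R,5S,7S)-4-(but-2-yn-1-yl)-7-hydroxy-5-methylnona-1,8-dien-3-one | C=C[C@@H](O)C[C@H](C)[C@@H](CC#CC)C(=O)C=C | intermediate (with its 7R epimer, ~1:1)
9 | (4S,6S,7R)-7-(but-2-yn-1-yl)-4-hydroxy-6-methylcyclohept-2-en-1-one | O[C@H]1C[C@H](C)[C@@H](CC#CC)C(=O)C=C1 | intermediate
10 | water | O | starting material
11 | (4S,6S,7R)-4-hydroxy-6-methyl-7-(2-oxobutyl)cyclohept-2-en-1-one | O[C@H]1C[C@H](C)[C@@H](CC(=O)CC)C(=O)C=C1 | intermediate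
12 | 2-propanol | CC(C)O | starting material
13 | (3S,4S,6S,7R)-4-hydroxy-3-(2-hydroxypropan-2-yl)-6-methyl-7-(2-oxobutyl)cycloheptan-1-one | O[C@H]1C[C@H](C)[C@@H](CC(=O)CC)C(=O)C[C@@H]1C(C)(C)O | intermediate
14 | 8-epi-8,11-dihydroxyguai-4-en-3-one | O[C@H]1C[C@H](C)[C@H]2CC(=O)C(C)=C2C[C@@H]1C(C)(C)O | intermediate
15 | angelic acid ((Z)-2-methylbut-2-enoic acid) | C/C=C(/C)C(=O)O | starting material
16 | 8-O-angeloyl-11-hydroxyguai-4-en-3-one | C/C=C(/C)C(=O)O[C@@H]1C[C@H](C)[C@H]2CC(=O)C(C)=C2C[C@@H]1C(C)(C)O | intermediate
17 | acetic anhydride | CC(=O)OC(C)=O | starting material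
18 | torilin | C/C=C(/C)C(=O)O[C@@H]1C[C@H](C)[C@H]2CC(=O)C(C)=C2C[C@@H]1C(C)(C)OC(C)=O | target

---

**Total steps:** 10. **Longest linear sequence:** 10 steps (from **1**).

**Three steps most likely to fail**
1. **Step 7 (radical hydroxyalkylation).** Facial selectivity at C7 may be wrong, and HAT at the activated C8–H may compete with HAT from 2-propanol.
   Fallback (different approach): add isopropenylmagnesium bromide to **11** with Cu catalysis, do a Co/PhSiH₃/O₂ Mukaiyama hydration to the tertiary alcohol, then oxidise C8–OH to the ketone, equilibrate C7 with DBU and reduce with L-Selectride.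
2. **Step 5 (RCM).** The internal alkyne may undergo enyne metathesis with the vinyl ketone, and the C8 epimers separate with difficulty.
   Fallback: close the ring by intramolecular Nozaki–Hiyama–Kishi coupling of a (Z)-β-iodoenone with the C8 aldehyde.
3. **Step 9 (Mitsunobu inversion).** The hindered β-branched carbinol next to the tertiary alcohol may give elimination or oxetane formation, or the angelate may isomerise.
   Fallback: oxidise **14** to the C8 ketone with Dess–Martin periodinane and reduce with L-Selectride (hydride anti to C7, giving OH cis to C11). Then esterify with angelic acid under Yamaguchi conditions (2,4,6-Cl₃C₆H₂COCl, Et₃N, DMAP).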